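**Conventions.** Ring atoms carry the locants of the target name: C1 = CH bearing the 3‑hydroxypropyl chain, C2 = quaternary carbon, C3 = CH–CH3, C4 and C5 = CH2, C6 = alkylidene carbon. C7 is the exocyclic olefin carbon (CH3 and CH2OH). The C16 chain is numbered C1'–C13' from the ring: methyls on C4', C8', C12'; olefins C3'=C4', C6'=C7', C11'=C12'. TT = (3E,6E,8S)‑4,8,12‑trimethyltrideca‑3,6,11‑trien‑1‑yl.

## The problem

The target is a monocyclic C30 diol. One cyclohexane ring carries a quaternary carbon C2 (methyl + C16 trienyl chain), a methyl at C3, a 3‑hydroxypropyl chain at C1, and at C6 a tetrasubstituted exocyclic olefin whose CH2OH is syn to C1 (Z). The three contiguous ring stereocentres are 1S,2R,3R: the C2 methyl is trans to the C3 methyl and cis to the C1 chain. In the chair that allylic strain from the Z‑CH2OH enforces, the C1 and C2 chains are trans‑diaxial and both methyls are equatorial. So C3 can control C2 (addition anti to the C3 methyl) and C2 can control C1 (axial attack anti to the axial chain), but nothing in the ring controls C3 or the C6=C7 geometry. The two ring carbons flanking C6 (methine C1, methylene C5) differ too little for a carbonyl olefination to tell them apart, so the geometry has to come from a stereospecific process. The side chain holds a skipped diene (E‑trisubstituted C3'=C4', E‑disubstituted C6'=C7') and a remote stereocentre C8' (S) that no ring atom can influence. Sensitive points are the doubly allylic C5' methylene, the allylic primary alcohol on a tetrasubstituted olefin, five olefins that must be told apart in any hydroboration or hydrogenation, and C1, which is epimerisable while C6 is a ketone. The feature that makes the key step possible: the only functionalised ring carbons C6 (sp2), C2 (chain) and C3 (methyl) stand 1,3,4 to one another, exactly as OMe, alkyl and methyl do in a 3‑alkyl‑4‑methylanisole. After Birch reduction, C3 lies γ to the C6 carbonyl across a C2=C3 olefin and can be created by an enantioselective 1,3‑proton shift from C1 to C3.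

## Retrosynthesis

**27 ⇒ 24 (through 26).** The C3''–O bond and the O–Si bond are cut: the 3‑hydroxypropyl chain is a hydroborated allyl group, and the allylic alcohol is carried as a silyl ether. An allyl group is the one three‑carbon unit that can be put on the hindered C1 through an enolate. The forward step asks only that 9‑BBN pick the single monosubstituted olefin of 24.

**24 ⇒ 23.** Two C–H bonds are cut, one at ring C5 and one at the C7 methyl. The tetrasubstituted olefin is read as the 1,4‑dihydro form of the s‑cis diene C5=C6–C7(=CH2)CH2OSi. In a 1,4‑addition the two termini end cis, so the new methyl must be cis to C5 and the CH2O group cis to C1, whatever the steric demand of C1 and C5. The alternative diene on the C1 side would create C1 in the same step, by hydrogen delivery anti to the axial C2 chain, which gives the wrong epimer. With the diene on the C5 side no stereocentre is touched.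

**23 ⇒ 20 + 22, 20 ⇒ 18.** The C6–C7 bond is cut by Suzuki–Miyaura coupling of enol triflate 20 with the 2‑borylallyl silyl ether 22 (from propargyl silyl ether 21). The triflate regiochemistry, and with it the olefin geometry, is decided by kinetic enolisation of ketone 18 toward the methylene C5. That is secured because H–C1 is equatorial and flanked by the quaternary C2.

**18 ⇒ 15.** The C2–CH3 and C1–allyl bonds are cut in one operation: conjugate methylation of enone 15, then allylation of the regiospecific enolate. Methyl must enter anti to the C3 methyl and allyl anti to the C2 chain. Both are the normal axial modes, so the precursor needs only the C3 stereocentre.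

**15 ⇒ 14 (key).** The C3–H bond is cut: 15 is the conjugated isomer of the achiral β,γ‑enone 14, and C3 is created by a catalyst‑controlled proton transfer. The precursor has no ring stereocentre at all. The forward step must deliver the proton to one face of C3 and must not racemise the product.

**14 ⇒ 12.** The ring is traced back to a benzene ring. Birch reduction of anisole 12 and mild hydrolysis place the carbonyl at C6 and leave the tetrasubstituted C2=C3 olefin. The forward step must leave the four chain olefins alone and must not conjugate the enone.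

**12 ⇒ 9 + 10.** The C2–C1' bond is cut by sp3–sp2 coupling of the Grignard reagent of bromide 9 with commercial aryl bromide 10. Joining the complete chain here, before any ring stereocentre exists, avoids a protected two‑carbon handle and a late fragment coupling.

**9 ⇒ 3 + 7.** The C5'–C6' bond of the skipped diene is cut between an E‑alkenylzirconocene and a primary allylic chloride. Alkyne 3 keeps all ten carbons and the stereocentre of (S)‑citronellal 1. Chloride 7 comes from homoprenyl bromide 4 through alcohol 5 by E‑selective allylic oxidation.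

## Roads not taken

**Alternative 1:** (the obvious route) Cut C6=C7 by carbonyl olefination and join the chain late. Forward: Stork–Danheiser chemistry on vinylogous ester A1, cuprate addition and allylation to ring ketone A2 with a protected two‑carbon arm, Horner–Wadsworth–Emmons reaction to enoate A3, and a late Negishi coupling of the arm with alkenyl iodide A4. The olefination is the weak point. The ketone is α‑branched and next to a quaternary carbon, and nothing in the mechanism distinguishes C1 from C5 or CH3 from CO2Et, so A3 forms slowly and as an E/Z mixture. A1 also needs a separate asymmetric entry, and the arm costs protection, deprotection and activation steps.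

**Alternative 2:** Cut the C1–C6 ring bond and both C7 substituent bonds at once by zirconocene‑mediated bicyclisation of the acyclic 1,7‑enyne A5 (C2/C3 from an Ireland–Claisen rearrangement). syn‑Carbometalation in zirconabicycle A6 would fix the olefin geometry. The fault is at C1: in the fused metallacycle the C1–CH2 bond must lie in the plane of the exocyclic olefin, i.e. equatorial. The ring then closes through the chair with the C3 methyl also equatorial, which is the 1,3‑cis arrangement, whereas the target has these groups trans (C1 chain axial). A6 is therefore expected as the C1 epimer. The route would also need stoichiometric zirconium and separate homologations of two C–Zr bonds.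

**Alternative 3:** Cut a latent C3''–C7 bond: a Grob fragmentation of cis‑decalin A7 (C3'' carbinol, ring‑fusion mesylate at C6), as a biomimetic step. It would give the aldehyde chain and the tetrasubstituted olefin stereospecifically. The nucleofuge, however, sits on a tertiary ring‑fusion carbon next to a quaternary carbon, where sulfonylation and clean ionisation are doubtful. A7 also has one ring and two stereocentres more than the product, so the run‑up is longer than the whole chosen route.

Key step: step 7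

Remark (assumption): the sense of induction of the amine catalyst in step 7 on this tetrasubstituted olefin is not known in advance; the pseudoenantiomeric series (quinine‑ or quinidine‑derived) that gives the 4R enone is the one used.

## Route

Step 1
Reactants: 1 (S)‑citronellal
Product: 3 (3S)‑3,7‑dimethyloct‑6‑en‑1‑yne, via alkenyl nonaflate 2 (not isolated)
Conditions: n‑C4F9SO2F, phosphazene base P2‑Et, DMF, −20 °C to rt
Reagents that add atoms: none
Why: One‑pot O‑sulfonylation of the aldehyde enolate and E2 elimination of the alkenyl nonaflate (dehydration of an enolisable aldehyde to a terminal alkyne); the stereocentre is not on a reacting carbon, and the acetylide formed under the base shields the propargylic hydrogen from allene isomerisation.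

Step 2
Reactants: 4 5‑bromo‑2‑methylpent‑2‑ene
Product: 5 (2E)‑5‑bromo‑2‑methylpent‑2‑en‑1‑ol
Conditions: SeO2 (cat.), t‑BuOOH, CH2Cl2, 0 °C to rt
Reagents that add atoms: tert‑butyl hydroperoxide, CC(C)(C)OO
Why: Selenium dioxide allylic oxidation (ene reaction, then [2,3] shift) attacks the methyl trans to the chain of a trisubstituted olefin and should give the E allylic alcohol; the primary bromide is inert.

Step 3
Reactants: 5 (2E)‑5‑bromo‑2‑methylpent‑2‑en‑1‑ol
Product: 7 (2E)‑5‑bromo‑1‑chloro‑2‑methylpent‑2‑ene, via allylic mesylate 6 (not isolated)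
Conditions: MsCl, 2,4,6‑collidine, LiCl, DMF, 0 °C
Reagents that add atoms: lithium chloride, [Li+].[Cl-]
Why: Mesylation and in situ SN2 displacement by chloride at the primary allylic carbon, without allylic transposition or loss of E geometry; the homoallylic bromide is much less reactive.

Step 4
Reactants: 3 (3S)‑3,7‑dimethyloct‑6‑en‑1‑yne; 7 (2E)‑5‑bromo‑1‑chloro‑2‑methylpent‑2‑ene
Product: 9 (3E,6E,8S)‑1‑bromo‑4,8,12‑trimethyltrideca‑3,6,11‑triene, via alkenylzirconocene 8 (not isolated)
Conditions: Cp2Zr(H)Cl, THF, rt; then 7, Pd(PPh3)4 (5 mol %), ZnCl2 (20 mol %), THF, rt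
Reagents that add atoms: none
Why: syn‑Hydrozirconation of the terminal alkyne gives the E‑alkenylzirconocene and leaves the trisubstituted olefin alone; palladium‑catalysed alkenyl–allyl coupling (Negishi type) should form C5'–C6' at the primary allylic terminus with retention of both olefin geometries, and the alkyl bromide does not add to zerovalent palladium under these conditions.

Step 5
Reactants: 9 (3E,6E,8S)‑1‑bromo‑4,8,12‑trimethyltrideca‑3,6,11‑triene; 10 2‑bromo‑4‑methoxy‑1‑methylbenzene
Product: 12 4‑methoxy‑1‑methyl‑2‑TT‑benzene, via Grignard reagent 11 (not isolated)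
Conditions: Mg, THF, rt; then 10, PdCl2(dppf) (3 mol %), THF, 50 °C
Reagents that add atoms: none
Why: Kumada coupling of a primary homoallylic Grignard reagent with an aryl bromide; the wide‑bite‑angle diphosphine suppresses β‑hydride elimination, and the trisubstituted homoallylic olefin does not scramble on this time scale.

Step 6
Reactants: 12 4‑methoxy‑1‑methyl‑2‑TT‑benzene
Product: 14 4‑methyl‑3‑TT‑cyclohex‑3‑en‑1‑one, via dienol ether 13 (not isolated)
Conditions: Li, NH3 (l), THF, t‑BuOH, −78 to −33 °C; then (CO2H)2, MeOH/H2O, rt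
Reagents that add atoms: water, O
Why: Birch reduction protonates the two unsubstituted positions ortho and meta to OMe, so the enol ether and the tetrasubstituted C2=C3 olefin remain, and isolated chain olefins are not reduced by Li/NH3; oxalic acid hydrolyses the enol ether without moving the olefin into conjugation.

Step 7
Reactants: 14 4‑methyl‑3‑TT‑cyclohex‑3‑en‑1‑one
Product: 15 (4R)‑4‑methyl‑3‑TT‑cyclohex‑2‑en‑1‑one
Conditions: chiral primary–tertiary diamine of the 9‑amino‑9‑deoxy‑epi‑cinchona type (10 mol %), aryl carboxylic acid (20 mol %), toluene, −25 °C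
Reagents that add atoms: none
Why: The primary amine condenses with the unhindered C6 ketone to an iminium ion, the tertiary amine of the catalyst removes a C1 proton (α to the iminium and allylic) to give the linear 2‑aminodiene C6(N)=C1–C2=C3, and the resulting ammonium returns the proton to C3 inside the chiral ion pair; hydrolysis of the conjugated iminium releases 15. The closest known reaction type is the amine‑catalysed enantioselective isomerisation of Birch‑derived cyclohex‑3‑enones to 4‑substituted cyclohex‑2‑enones. No ring is closed. The one new stereocentre, ring C3, is set by the catalyst alone, since the C8' centre of the chain is too far away to matter. The step needs site selectivity, enantiofacial selectivity at a carbon bearing a methyl and a ring methylene, and a product that does not re‑enter the cycle. Site selectivity is inherent, because enamine formation toward C5 is unproductive and only protonation at C3 leads to a conjugated product. Conjugation makes 15 the thermodynamic sink, and low temperature with a stop at full conversion should limit racemisation by the reverse path. The tetrasubstituted C2=C3 olefin is more hindered than the trisubstituted olefins on which this reaction type rests, and that is the main risk.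

Step 8
Reactants: 15 (4R)‑4‑methyl‑3‑TT‑cyclohex‑2‑en‑1‑one
Product: 18 (2S,3R,4R)‑3,4‑dimethyl‑2‑(prop‑2‑en‑1‑yl)‑3‑TT‑cyclohexan‑1‑one, via silyl enol ether 16 (not isolated), via lithium enolate 17 (not isolated)
Conditions: Me2CuLi (from CuI and MeLi), Me3SiCl, THF, −78 to −30 °C; volatiles removed; MeLi, THF, 0 °C; then allyl bromide, HMPA, −78 to 0 °C
Reagents that add atoms: lithium dimethylcuprate, [Li+].C[Cu-]C; allyl bromide, C=CCBr
Why: Silyl chloride‑accelerated cuprate 1,4‑addition puts methyl on C2 anti to the pseudoaxial C3 methyl (axial attack), so the two methyls are trans; the regiospecific lithium enolate from silyl enol ether cleavage is then allylated axially at C1 in the conformer with the C16 chain axial and both methyls equatorial. The opposite face is blocked by that axial chain or, after ring inversion, by an axial C3 methyl in a 1,3 relation, so allyl should end cis to the C2 methyl (conjugate addition–enolate trapping).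

Step 9
Reactants: 18 (2S,3R,4R)‑3,4‑dimethyl‑2‑(prop‑2‑en‑1‑yl)‑3‑TT‑cyclohexan‑1‑one
Product: 20 (4R,5R,6S)‑4,5‑dimethyl‑6‑(prop‑2‑en‑1‑yl)‑5‑TT‑cyclohex‑1‑en‑1‑yl trifluoromethanesulfonate, via potassium enolate 19 (not isolated)
Conditions: KN(SiMe3)2, THF, −78 °C; then PhNTf2, −78 to 0 °C
Reagents that add atoms: N‑phenylbis(trifluoromethanesulfonimide), O=S(=O)(N(c1ccccc1)S(=O)(=O)C(F)(F)F)C(F)(F)F
Why: Kinetic deprotonation takes the methylene C5, because H–C1 is equatorial (poorly aligned with the carbonyl) and shielded by the quaternary C2; O‑sulfonylation then gives the less substituted enol triflate without touching the C1 stereocentre.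

Step 10
Reactants: 21 tert‑butyldimethyl(prop‑2‑yn‑1‑yloxy)silane
Product: 22 tert‑butyldimethyl{[2‑(4,4,5,5‑tetramethyl‑1,3,2‑dioxaborolan‑2‑yl)prop‑2‑en‑1‑yl]oxy}silane
Conditions: B2pin2, CuCl (5 mol %), 1,3‑dimesitylimidazolinium chloride (5 mol %), NaOt‑Bu (10 mol %), MeOH, THF, −15 °C
Reagents that add atoms: bis(pinacolato)diboron, CC1(C)OB(OC1(C)C)B1OC(C)(C)C(C)(C)O1
Why: Copper‑catalysed protoboration of a terminal alkyne (borylcupration, then protonation by methanol); with an N‑aryl carbene ligand and a propargylic oxygen, boron should end on the internal carbon.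

Step 11
Reactants: 20 (4R,5R,6S)‑4,5‑dimethyl‑6‑(prop‑2‑en‑1‑yl)‑5‑TT‑cyclohex‑1‑en‑1‑yl trifluoromethanesulfonate; 22 tert‑butyldimethyl{[2‑(4,4,5,5‑tetramethyl‑1,3,2‑dioxaborolan‑2‑yl)prop‑2‑en‑1‑yl]oxy}silane
Product: 23 tert‑butyl{[2‑[(4R,5R,6S)‑4,5‑dimethyl‑6‑(prop‑2‑en‑1‑yl)‑5‑TT‑cyclohex‑1‑en‑1‑yl]prop‑2‑en‑1‑yl]oxy}dimethylsilane
Conditions: PdCl2(dppf) (5 mol %), K3PO4, 1,4‑dioxane/H2O, 60 °C
Reagents that add atoms: none
Why: Suzuki–Miyaura coupling of an alkenyl triflate with an alkenylboronate forms the C6–C7 bond and the 2‑substituted 1,3‑diene; no stereocentre or olefin geometry is at stake, and a Heck closure onto the allyl group would need a four‑membered or 5‑endo ring.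

Step 12
Reactants: 23 tert‑butyl{[2‑[(4R,5R,6S)‑4,5‑dimethyl‑6‑(prop‑2‑en‑1‑yl)‑5‑TT‑cyclohex‑1‑en‑1‑yl]prop‑2‑en‑1‑yl]oxy}dimethylsilane
Product: 24 tert‑butyl{[(2Z)‑2‑[(2S,3R,4R)‑3,4‑dimethyl‑2‑(prop‑2‑en‑1‑yl)‑3‑TT‑cyclohexylidene]propyl]oxy}dimethylsilane
Conditions: (η6‑naphthalene)Cr(CO)3 (20 mol %), H2 (50 atm), THF, 45 °C
Reagents that add atoms: none
Why: Chromium tricarbonyl‑catalysed 1,4‑hydrogenation: the diene binds η4 in its s‑cis form and both hydrogens go to the termini (C5 and the exocyclic CH2), so in the new C6=C7 bond the new methyl is cis to C5 and CH2OSi is cis to C1 by topology alone; isolated and skipped olefins cannot bind η4 and should stay untouched, and no stereocentre is formed, so the face of complexation does not matter.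

Step 13
Reactants: 24 tert‑butyl{[(2Z)‑2‑[(2S,3R,4R)‑3,4‑dimethyl‑2‑(prop‑2‑en‑1‑yl)‑3‑TT‑cyclohexylidene]propyl]oxy}dimethylsilane
Product: 26 3‑[(1S,2R,3R,6Z)‑6‑{1‑[(tert‑butyldimethylsilyl)oxy]propan‑2‑ylidene}‑2,3‑dimethyl‑2‑TT‑cyclohexyl]propan‑1‑ol, via trialkylborane 25 (not isolated)
Conditions: 9‑BBN, THF, 0 °C to rt; then NaOH, H2O2, H2O, 0 °C
Reagents that add atoms: hydrogen peroxide, OO
Why: Anti‑Markovnikov hydroboration–oxidation; 9‑BBN reacts with the one monosubstituted olefin far faster than with the tetrasubstituted, the two trisubstituted and the α‑branched E‑disubstituted olefins.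

Step 14
Reactants: 26 3‑[(1S,2R,3R,6Z)‑6‑{1‑[(tert‑butyldimethylsilyl)oxy]propan‑2‑ylidene}‑2,3‑dimethyl‑2‑TT‑cyclohexyl]propan‑1‑ol
Product: 27 3‑[(1S,2R,3R,6Z)‑6‑(1‑hydroxypropan‑2‑ylidene)‑2,3‑dimethyl‑2‑TT‑cyclohexyl]propan‑1‑ol (target)
Conditions: Bu4NF, THF, 0 °C to rt
Reagents that add atoms: none
Why: Fluoride cleavage of the primary silyl ether under non‑acidic conditions, which spares the allylic alcohol and the skipped diene.

## Compound list

1 | (3S)‑3,7‑dimethyloct‑6‑enal, (S)‑citronellal | CC(C)=CCC[C@H](C)CC=O | starting material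
2 | (3S)‑3,7‑dimethylocta‑1,6‑dien‑1‑yl nonafluorobutane‑1‑sulfonate (E/Z mixture) | CC(C)=CCC[C@H](C)C=COS(=O)(=O)C(F)(F)C(F)(F)C(F)(F)C(F)(F)F | intermediate
3 | (3S)‑3,7‑dimethyloct‑6‑en‑1‑yne | CC(C)=CCC[C@H](C)C#C | intermediate
4 | 5‑bromo‑2‑methylpent‑2‑ene | CC(C)=CCCBr | starting material
5 | (2E)‑5‑bromo‑2‑methylpent‑2‑en‑1‑ol | OC/C(C)=C/CCBr | intermediate
6 | (2E)‑5‑bromo‑2‑methylpent‑2‑en‑1‑yl methanesulfonate | CS(=O)(=O)OC/C(C)=C/CCBr | intermediate
7 | (2E)‑5‑bromo‑1‑chloro‑2‑methylpent‑2‑ene | ClC/C(C)=C/CCBr | intermediate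
8 | chlorobis(cyclopentadienyl)[(1E,3S)‑3,7‑dimethylocta‑1,6‑dien‑1‑yl]zirconium | CC(C)=CCC[C@H](C)/C=C/[Zr](Cl)(C1C=CC=C1)C1C=CC=C1 | intermediate
9 | (3E,6E,8S)‑1‑bromo‑4,8,12‑trimethyltrideca‑3,6,11‑triene | CC(C)=CCC[C@H](C)/C=C/C/C(C)=C/CCBr | intermediate
10 | 2‑bromo‑4‑methoxy‑1‑methylbenzene (3‑bromo‑4‑methylanisole) | COc1ccc(C)c(Br)c1 | starting material
11 | [(3E,6E,8S)‑4,8,12‑trimethyltrideca‑3,6,11‑trien‑1‑yl]magnesium bromide | CC(C)=CCC[C@H](C)/C=C/C/C(C)=C/CC[Mg]Br | intermediate
12 | 4‑methoxy‑1‑methyl‑2‑[(3E,6E,8S)‑4,8,12‑trimethyltrideca‑3,6,11‑trien‑1‑yl]benzene | CC(C)=CCC[C@H](C)/C=C/C/C(C)=C/CCc1cc(OC)ccc1C | intermediate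
13 | 1‑methoxy‑4‑methyl‑5‑[(3E,6E,8S)‑4,8,12‑trimethyltrideca‑3,6,11‑trien‑1‑yl]cyclohexa‑1,4‑diene | CC(C)=CCC[C@H](C)/C=C/C/C(C)=C/CCC1=C(C)CC=C(OC)C1 | intermediate
14 | 4‑methyl‑3‑[(3E,6E,8S)‑4,8,12‑trimethyltrideca‑3,6,11‑trien‑1‑yl]cyclohex‑3‑en‑1‑one | CC(C)=CCC[C@H](C)/C=C/C/C(C)=C/CCC1=C(C)CCC(=O)C1 | intermediate
15 | (4R)‑4‑methyl‑3‑[(3E,6E,8S)‑4,8,12‑trimethyltrideca‑3,6,11‑trien‑1‑yl]cyclohex‑2‑en‑1‑one | CC(C)=CCC[C@H](C)/C=C/C/C(C)=C/CCC1=CC(=O)CC[C@H]1C | intermediate
16 | {[(3R,4R)‑3,4‑dimethyl‑3‑[(3E,6E,8S)‑4,8,12‑trimethyltrideca‑3,6,11‑trien‑1‑yl]cyclohex‑1‑en‑1‑yl]oxy}trimethylsilane | CC(C)=CCC[C@H](C)/C=C/C/C(C)=C/CC[C@]1(C)[C@H](C)CCC(O[Si](C)(C)C)=C1 | intermediate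
17 | lithium (3R,4R)‑3,4‑dimethyl‑3‑[(3E,6E,8S)‑4,8,12‑trimethyltrideca‑3,6,11‑trien‑1‑yl]cyclohex‑1‑en‑1‑olate | CC(C)=CCC[C@H](C)/C=C/C/C(C)=C/CC[C@]1(C)[C@H](C)CCC([O-])=C1.[Li+] | intermediate
18 | (2S,3R,4R)‑3,4‑dimethyl‑2‑(prop‑2‑en‑1‑yl)‑3‑[(3E,6E,8S)‑4,8,12‑trimethyltrideca‑3,6,11‑trien‑1‑yl]cyclohexan‑1‑one | CC(C)=CCC[C@H](C)/C=C/C/C(C)=C/CC[C@]1(C)[C@H](C)CCC(=O)[C@H]1CC=C | intermediate
19 | potassium (4R,5R,6S)‑4,5‑dimethyl‑6‑(prop‑2‑en‑1‑yl)‑5‑[(3E,6E,8S)‑4,8,12‑trimethyltrideca‑3,6,11‑trien‑1‑yl]cyclohex‑1‑en‑1‑olate | CC(C)=CCC[C@H](C)/C=C/C/C(C)=C/CC[C@]1(C)[C@H](C)CC=C([O-])[C@H]1CC=C.[K+] | intermediate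
20 | (4R,5R,6S)‑4,5‑dimethyl‑6‑(prop‑2‑en‑1‑yl)‑5‑[(3E,6E,8S)‑4,8,12‑trimethyltrideca‑3,6,11‑trien‑1‑yl]cyclohex‑1‑en‑1‑yl trifluoromethanesulfonate | CC(C)=CCC[C@H](C)/C=C/C/C(C)=C/CC[C@]1(C)[C@H](C)CC=C(OS(=O)(=O)C(F)(F)F)[C@H]1CC=C | intermediate
21 | tert‑butyldimethyl(prop‑2‑yn‑1‑yloxy)silane | C#CCO[Si](C)(C)C(C)(C)C | starting material
22 | tert‑butyldimethyl{[2‑(4,4,5,5‑tetramethyl‑1,3,2‑dioxaborolan‑2‑yl)prop‑2‑en‑1‑yl]oxy}silane | C=C(CO[Si](C)(C)C(C)(C)C)B1OC(C)(C)C(C)(C)O1 | intermediate
23 | tert‑butyl{[2‑[(4R,5R,6S)‑4,5‑dimethyl‑6‑(prop‑2‑en‑1‑yl)‑5‑[(3E,6E,8S)‑4,8,12‑trimethyltrideca‑3,6,11‑trien‑1‑yl]cyclohex‑1‑en‑1‑yl]prop‑2‑en‑1‑yl]oxy}dimethylsilane | CC(C)=CCC[C@H](C)/C=C/C/C(C)=C/CC[C@]1(C)[C@H](C)CC=C(C(=C)CO[Si](C)(C)C(C)(C)C)[C@H]1CC=C | intermediate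
24 | tert‑butyl{[(2Z)‑2‑[(2S,3R,4R)‑3,4‑dimethyl‑2‑(prop‑2‑en‑1‑yl)‑3‑[(3E,6E,8S)‑4,8,12‑trimethyltrideca‑3,6,11‑trien‑1‑yl]cyclohexylidene]propyl]oxy}dimethylsilane | CC(C)=CCC[C@H](C)/C=C/C/C(C)=C/CC[C@]1(C)[C@H](C)CC/C(=C(\C)CO[Si](C)(C)C(C)(C)C)[C@H]1CC=C | intermediate
25 | 9‑{3‑[(1S,2R,3R,6Z)‑6‑{1‑[(tert‑butyldimethylsilyl)oxy]propan‑2‑ylidene}‑2,3‑dimethyl‑2‑[(3E,6E,8S)‑4,8,12‑trimethyltrideca‑3,6,11‑trien‑1‑yl]cyclohexyl]propyl}‑9‑borabicyclo[3.3.1]nonane | CC(C)=CCC[C@H](C)/C=C/C/C(C)=C/CC[C@]1(C)[C@H](C)CC/C(=C(\C)CO[Si](C)(C)C(C)(C)C)[C@H]1CCCB1C2CCCC1CCC2 | intermediate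
26 | 3‑[(1S,2R,3R,6Z)‑6‑{1‑[(tert‑butyldimethylsilyl)oxy]propan‑2‑ylidene}‑2,3‑dimethyl‑2‑[(3E,6E,8S)‑4,8,12‑trimethyltrideca‑3,6,11‑trien‑1‑yl]cyclohexyl]propan‑1‑ol | CC(C)=CCC[C@H](C)/C=C/C/C(C)=C/CC[C@]1(C)[C@H](C)CC/C(=C(\C)CO[Si](C)(C)C(C)(C)C)[C@H]1CCCO | intermediate
27 | 3‑[(1S,2R,3R,6Z)‑6‑(1‑hydroxypropan‑2‑ylidene)‑2,3‑dimethyl‑2‑[(3E,6E,8S)‑4,8,12‑trimethyltrideca‑3,6,11‑trien‑1‑yl]cyclohexyl]propan‑1‑ol | CC(C)=CCC[C@H](C)/C=C/C/C(C)=C/CC[C@]1(C)[C@H](C)CC/C(=C(\C)CO)[C@H]1CCCO | target

## Step count and risks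

Total: 14 steps. Longest linear sequence: 12 steps (4 → 27 through steps 2–9 and 11–14); steps 1 and 10 are side branches.

**Step 7 (key step).** The likeliest failure is poor enantiofacial discrimination in the proton return to C3. The dienamine terminus is fully substituted and flanked by the C16 chain on C2, and dienamine formation may be slow enough for product racemisation by the reverse path to catch up. Because the chain stereocentre is already present, any loss shows up as an inseparable diastereomer. The fallback sets out from 14 and returns at 15. Acid‑ or DBU‑mediated conjugation gives the racemic enone (4RS)‑4‑methyl‑3‑TT‑cyclohex‑2‑en‑1‑one F1. Corey–Bakshi–Shibata reduction (oxazaborolidine, BH3·SMe2) turns its two ring enantiomers into diastereomeric allylic alcohols with the same carbinol configuration. The (1S,4R)‑4‑methyl‑3‑TT‑cyclohex‑2‑en‑1‑ol F2 is separated by chromatography and oxidised back with MnO2 to 15.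

**Step 12.** The hindered diene, crowded by the axial allyl group on C1 and the silyloxymethyl group, may fail to reach the η4 s‑cis complex. The catalyst could then move the skipped chain diene into conjugation and reduce it. The fallback sets out from 18 and returns at 24, giving up mechanistic control of geometry for a separation. Horner–Wadsworth–Emmons olefination (triethyl 2‑phosphonopropionate, NaH, toluene, heat) gives the enoate ethyl 2‑[(2S,3R,4R)‑3,4‑dimethyl‑2‑(prop‑2‑en‑1‑yl)‑3‑TT‑cyclohexylidene]propanoate F3 as an E/Z mixture. The Z isomer F4 is isolated by chromatography, and the E isomer is re‑equilibrated photochemically and recycled. Reduction with i‑Bu2AlH gives the allylic alcohol (2Z)‑2‑[(2S,3R,4R)‑3,4‑dimethyl‑2‑(prop‑2‑en‑1‑yl)‑3‑TT‑cyclohexylidene]propan‑1‑ol F5, and silylation (t‑BuMe2SiCl, imidazole) gives 24.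

**Step 8.** C‑Allylation of the tetrasubstituted lithium enolate next to the quaternary carbon may be slow. Proton transfer, O‑allylation or attack through the ring‑inverted conformer would then lower yield and facial selectivity. The fallback sets out from 16 (made from 15 as in step 8) and returns at 18. The enolate 17 is O‑acylated with allyl chloroformate to the allyl enol carbonate prop‑2‑en‑1‑yl (3R,4R)‑3,4‑dimethyl‑3‑TT‑cyclohex‑1‑en‑1‑yl carbonate F6. Palladium‑catalysed decarboxylative Tsuji allylation (Pd(PPh3)4, THF) then forms the C1–allyl bond inside an ion pair instead of by bimolecular alkylation.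

**Step 1.** Base‑induced 1,4‑elimination of the nonaflate to an allene, or prototropic scrambling at the propargylic carbon, would lower yield and erode the C8' configuration. The fallback sets out from 1 and returns at 3. Condensation with morpholine gives the enamine 4‑[(1E,3S)‑3,7‑dimethylocta‑1,6‑dien‑1‑yl]morpholine F7. Its CuCl/O2 cleavage removes one carbon and gives (2S)‑2,6‑dimethylhept‑5‑enal F8. Ohira–Bestmann homologation (dimethyl (1‑diazo‑2‑oxopropyl)phosphonate, K2CO3, MeOH, 0 °C) puts the carbon back as the alkyne of 3.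

## Further compounds

F1 | step 7 | (4RS)‑4‑methyl‑3‑[(3E,6E,8S)‑4,8,12‑trimethyltrideca‑3,6,11‑trien‑1‑yl]cyclohex‑2‑en‑1‑one | CC(C)=CCC[C@H](C)/C=C/C/C(C)=C/CCC1=CC(=O)CCC1C
F2 | step 7 | (1S,4R)‑4‑methyl‑3‑[(3E,6E,8S)‑4,8,12‑trimethyltrideca‑3,6,11‑trien‑1‑yl]cyclohex‑2‑en‑1‑ol | CC(C)=CCC[C@H](C)/C=C/C/C(C)=C/CCC1=C[C@@H](O)CC[C@H]1C
F3 | step 12 | ethyl 2‑[(2S,3R,4R)‑3,4‑dimethyl‑2‑(prop‑2‑en‑1‑yl)‑3‑[(3E,6E,8S)‑4,8,12‑trimethyltrideca‑3,6,11‑trien‑1‑yl]cyclohexylidene]propanoate (E/Z mixture) | CC(C)=CCC[C@H](C)/C=C/C/C(C)=C/CC[C@]1(C)[C@H](C)CCC(=C(C)C(=O)OCC)[C@H]1CC=C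
F4 | step 12 | ethyl (2Z)‑2‑[(2S,3R,4R)‑3,4‑dimethyl‑2‑(prop‑2‑en‑1‑yl)‑3‑[(3E,6E,8S)‑4,8,12‑trimethyltrideca‑3,6,11‑trien‑1‑yl]cyclohexylidene]propanoate | CC(C)=CCC[C@H](C)/C=C/C/C(C)=C/CC[C@]1(C)[C@H](C)CC/C(=C(\C)C(=O)OCC)[C@H]1CC=C
F5 | step 12 | (2Z)‑2‑[(2S,3R,4R)‑3,4‑dimethyl‑2‑(prop‑2‑en‑1‑yl)‑3‑[(3E,6E,8S)‑4,8,12‑trimethyltrideca‑3,6,11‑trien‑1‑yl]cyclohexylidene]propan‑1‑ol | CC(C)=CCC[C@H](C)/C=C/C/C(C)=C/CC[C@]1(C)[C@H](C)CC/C(=C(\C)CO)[C@H]1CC=C
F6 | step 8 | prop‑2‑en‑1‑yl (3R,4R)‑3,4‑dimethyl‑3‑[(3E,6E,8S)‑4,8,12‑trimethyltrideca‑3,6,11‑trien‑1‑yl]cyclohex‑1‑en‑1‑yl carbonate | CC(C)=CCC[C@H](C)/C=C/C/C(C)=C/CC[C@]1(C)[C@H](C)CCC(OC(=O)OCC=C)=C1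
F7 | step 1 | 4‑[(1E,3S)‑3,7‑dimethylocta‑1,6‑dien‑1‑yl]morpholine | CC(C)=CCC[C@H](C)/C=C/N1CCOCC1
F8 | step 1 | (2S)‑2,6‑dimethylhept‑5‑enal | CC(C)=CCC[C@H](C)C=O
A1 | alternative 1 | 3‑ethoxy‑6‑methylcyclohex‑2‑en‑1‑one (racemic) | CCOC1=CC(=O)C(C)CC1
A2 | alternative 1 | (2S,3R,4R)‑3‑{2‑[(tert‑butyldimethylsilyl)oxy]ethyl}‑3,4‑dimethyl‑2‑(prop‑2‑en‑1‑yl)cyclohexan‑1‑one | CC(C)(C)[Si](C)(C)OCC[C@]1(C)[C@H](C)CCC(=O)[C@H]1CC=C
A3 | alternative 1 | ethyl 2‑[(2S,3R,4R)‑3‑{2‑[(tert‑butyldimethylsilyl)oxy]ethyl}‑3,4‑dimethyl‑2‑(prop‑2‑en‑1‑yl)cyclohexylidene]propanoate (E/Z mixture) | CC(C)(C)[Si](C)(C)OCC[C@]1(C)[C@H](C)CCC(=C(C)C(=O)OCC)[C@H]1CC=C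
A4 | alternative 1 | (1E,4E,6S)‑1‑iodo‑2,6,10‑trimethylundeca‑1,4,9‑triene | CC(C)=CCC[C@H](C)/C=C/C/C(C)=C/I
A5 | alternative 2 | (6R,7S,10E,13E,15S)‑7‑ethenyl‑6,7,11,15,19‑pentamethylicosa‑10,13,18‑trien‑2‑yne | CC(C)=CCC[C@H](C)/C=C/C/C(C)=C/CC[C@](C=C)(C)[C@H](C)CCC#CC
A6 | alternative 2 | bis(cyclopentadienyl)zirconacyclopentene fused to the cyclohexane across C6 and C1 (C7 methyl on the ring sp2 carbon next to zirconium), drawn as the expected C1 epimer | CC(C)=CCC[C@H](C)/C=C/C/C(C)=C/CC[C@]1(C)[C@H](C)CCC2=C(C)[Zr](C3C=CC=C3)(C3C=CC=C3)C[C@H]12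
A7 | alternative 3 | cis‑fused decalin with C3'' carbinol, C7 bearing methyl and (tert‑butyldimethylsilyloxy)methyl, ring‑fusion C6 methanesulfonate, C2 methyl and TT chain, C3 methyl | CC(C)=CCC[C@H](C)/C=C/C/C(C)=C/CC[C@]1(C)[C@H](C)CC[C@@]2(OS(C)(=O)=O)[C@](C)(CO[Si](C)(C)C(C)(C)C)[C@H](O)CC[C@@H]12
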